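The synthesis rests on cutting the C3–C3a bond of the pyrrole ring. The precursor is an N-trifluoroacetyl anilinoacetaldehyde diethyl acetal that already carries both benzenoid bromines and the methoxy group. In acid its acetal carbon becomes an oxocarbenium ion that attacks the benzene ring. One operation therefore forges C3–C3a, closes the five-membered ring and aromatises it. The step exploits the para relationship of C3a and the methoxy-bearing C6 on the benzene ring. C7, the other carbon ortho to N1, is occupied by bromine, so the only open site is the activated one. A carboxyl group guards that carbon during dibromination and is then removed. The labile C3 bromine comes last.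

Key step: step 5

Remark on the chemistry: the dibromoaniline is a weak, ortho-hindered nucleophile, so the N–CH2 bond is made by reductive amination with 2,2-diethoxyacetaldehyde (a catalogue glyoxal mono-acetal) and not by SN2 displacement on the sluggish bromoacetaldehyde acetal.

Step 1
Reactants: 1 2-amino-4-methoxybenzoic acid
Product: 3 2-amino-3,5-dibromo-4-methoxybenzoic acid, via monobromo acid 2 (not isolated)
Conditions: Br2 (2.05 equiv), AcOH, 15 °C to rt; pour into water, wash free of bromide
Reagents that add atoms: bromine, BrBr
Why: Electrophilic aromatic bromination: NH2 and OMe jointly activate C5, C3 and C1, the carboxyl group occupies C1, so two equivalents of bromine should fill C5 and then C3, while the acidic non-aqueous medium keeps the carboxyl group protonated and so holds back ipso-bromodecarboxylation.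

Step 2
Reactants: 3 2-amino-3,5-dibromo-4-methoxybenzoic acid
Product: 4 2,4-dibromo-3-methoxyaniline
Conditions: 3 M aq. H2SO4/AcOH (1:1), reflux; basic work-up
Reagents that add atoms: none
Why: Acid-promoted protodecarboxylation of an electron-rich anthranilic acid: the proton adds ipso at C1 (ortho to NH2, para to OMe), CO2 leaves from the arenium ion, and the non-nucleophilic hydrogen sulfate medium contains nothing that could cleave the methyl ether or carry bromine off the ring.

Step 3
Reactants: 4 2,4-dibromo-3-methoxyaniline; 5 2,2-diethoxyacetaldehyde
Product: 7 2,4-dibromo-N-(2,2-diethoxyethyl)-3-methoxyaniline, via imine 6 (not isolated)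
Conditions: 5 (1.5 equiv), NaBH(OAc)3 (2.5 equiv), AcOH (3 equiv), ClCH2CH2Cl, rt
Reagents that add atoms: none
Why: Borch-type reductive amination: the very electrophilic α,α-dialkoxy aldehyde condenses even with a weakly basic aniline, NaBH(OAc)3 reduces the protonated imine without touching acetal or aryl bromide, and the hindered secondary aniline formed should not react a second time.

Step 4
Reactants: 7 2,4-dibromo-N-(2,2-diethoxyethyl)-3-methoxyaniline
Product: 8 N-(2,4-dibromo-3-methoxyphenyl)-N-(2,2-diethoxyethyl)-2,2,2-trifluoroacetamide
Conditions: (CF3CO)2O (1.5 equiv), pyridine (2 equiv), CH2Cl2, 0 °C to rt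
Reagents that add atoms: trifluoroacetic anhydride, O=C(OC(=O)C(F)(F)F)C(F)(F)F
Why: N-acylation with a highly reactive anhydride overcomes the low nucleophilicity of the ortho-bromo secondary aniline, and pyridine buffers the liberated acid so that the acetal stays intact.

Step 5
Reactants: 8 N-(2,4-dibromo-3-methoxyphenyl)-N-(2,2-diethoxyethyl)-2,2,2-trifluoroacetamide
Product: 10 1-(5,7-dibromo-6-methoxy-1H-indol-1-yl)-2,2,2-trifluoroethan-1-one, via 3-ethoxyindoline 9 (not isolated)
Conditions: CF3CO2H, (CF3CO)2O (5 equiv), 0.05 M, reflux, N2
Reagents that add atoms: none
Why: TFA protonates one ethoxy group of 8 and expels ethanol, the oxocarbenium carbon attacks aryl C6 (the future C3a) in an intramolecular electrophilic aromatic substitution to give 3-ethoxyindoline 9, and acid-induced loss of the second ethanol across C2–C3 aromatises the new ring to 10, while the anhydride turns both ethanol molecules into ethyl trifluoroacetate and keeps the medium dry. The closest known reaction type is the Nordlander indole synthesis, the TFA/TFAA cyclisation of N-trifluoroacetyl anilinoacetaldehyde acetals, a Friedel–Crafts relative of the Pomeranz–Fritsch closure. The pyrrole ring closes 5-exo-trig with respect to the C=O+ bond, and the arene C1–C6 bond becomes the endocyclic C7a–C3a bond. No stereocentre remains, since C3 of 9 forms as a racemate and is flattened by the elimination. The step needs site selectivity between the two carbons ortho to nitrogen, and the substrate secures it because C2 carries bromine whereas C6 is free and para to the methoxy oxygen, whose donation has to outweigh two meta bromines. The product must also survive the acid, which the N-trifluoroacetyl group ensures by keeping nitrogen non-basic and the indole too electron-poor for oligomerisation or C3 acylation.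

Step 6
Reactants: 10 1-(5,7-dibromo-6-methoxy-1H-indol-1-yl)-2,2,2-trifluoroethan-1-one
Product: 11 5,7-dibromo-6-methoxy-1H-indole
Conditions: K2CO3 (0.2 equiv), MeOH, rt
Reagents that add atoms: none
Why: Base-catalysed methanolysis (transacylation): an N-trifluoroacetylindole is a strongly activated amide with a stabilised indolide leaving group, made more labile here by the peri-like C7 bromine, so it should cleave at room temperature without touching the aryl bromides or the ether.

Step 7
Reactants: 11 5,7-dibromo-6-methoxy-1H-indole
Product: 12 3,5,7-tribromo-6-methoxy-1H-indole
Conditions: NBS (1.0 equiv), DMF, 0 °C, dark; aq. Na2S2O3/NaHCO3 work-up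
Reagents that add atoms: N-bromosuccinimide, O=C1CCC(=O)N1Br
Why: Electrophilic substitution at C3, the enamine-type β-carbon and most nucleophilic position of a free indole; one equivalent of NBS in the cold should stop at monobromination because C4 is meta to the methoxy group and unactivated, and C2 reacts only after C3 is filled.

Compound list
1 | 2-amino-4-methoxybenzoic acid | COc1ccc(C(=O)O)c(N)c1 | starting material
2 | 2-amino-5-bromo-4-methoxybenzoic acid | COc1cc(N)c(C(=O)O)cc1Br | intermediate (not isolated)
3 | 2-amino-3,5-dibromo-4-methoxybenzoic acid | COc1c(Br)cc(C(=O)O)c(N)c1Br | intermediate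
4 | 2,4-dibromo-3-methoxyaniline | COc1c(Br)ccc(N)c1Br | intermediate
5 | 2,2-diethoxyacetaldehyde | CCOC(C=O)OCC | starting material
6 | (E)-N-(2,4-dibromo-3-methoxyphenyl)-2,2-diethoxyethan-1-imine | CCOC(/C=N/c1ccc(Br)c(OC)c1Br)OCC | intermediate (not isolated)
7 | 2,4-dibromo-N-(2,2-diethoxyethyl)-3-methoxyaniline | CCOC(CNc1ccc(Br)c(OC)c1Br)OCC | intermediate
8 | N-(2,4-dibromo-3-methoxyphenyl)-N-(2,2-diethoxyethyl)-2,2,2-trifluoroacetamide | CCOC(CN(C(=O)C(F)(F)F)c1ccc(Br)c(OC)c1Br)OCC | intermediate
9 | (±)-1-(5,7-dibromo-3-ethoxy-6-methoxy-2,3-dihydro-1H-indol-1-yl)-2,2,2-trifluoroethan-1-one (racemic at C3) | CCOC1CN(C(=O)C(F)(F)F)c2c1cc(Br)c(OC)c2Br | intermediate (not isolated)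
10 | 1-(5,7-dibromo-6-methoxy-1H-indol-1-yl)-2,2,2-trifluoroethan-1-one | COc1c(Br)cc2ccn(C(=O)C(F)(F)F)c2c1Br | intermediate
11 | 5,7-dibromo-6-methoxy-1H-indole | COc1c(Br)cc2cc[nH]c2c1Br | intermediate
12 | 3,5,7-tribromo-6-methoxy-1H-indole | COc1c(Br)cc2c(Br)c[nH]c2c1Br | target

Total step count: 7
Longest linear sequence: 7 steps (1 to 12)

Steps most likely to fail

**Step 5 carries the main risk.**
- The attacked carbon is meta to two bromines. The methoxy group, squeezed between those bromines, is twisted out of the ring plane and donates less than an unhindered one.
- Ring closure may therefore be slower than decomposition of the ionised acetal. It may also be slower than loss of the N-acyl group followed by acylation of the freed indole.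
- The fallback sets out from 4 and comes back at 11. It makes the C3–C3a bond by cross-coupling instead of electrophilic attack.
- NIS with catalytic TFA in MeCN should iodinate the one activated free carbon to give 2,4-dibromo-6-iodo-3-methoxyaniline F1.
- Sonogashira coupling with trimethylsilylacetylene (PdCl2(PPh3)2, CuI, Et3N, rt) should engage only the C–I bond and give 2,4-dibromo-3-methoxy-6-[(trimethylsilyl)ethynyl]aniline F2.
- K2CO3 in MeOH frees 2,4-dibromo-6-ethynyl-3-methoxyaniline F3.
- CuI in DMF at 100 °C then closes N1–C2 by 5-endo-dig hydroamination to 11.

**Step 2 is second.**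
- Ipso-protonation at C1 suffers from the same electronic handicap as step 5.
- Long heating in strong acid may allow proton attack at the bromine-bearing carbons, leading to loss or migration of bromine, or slow cleavage of the ether.
- The fallback sets out from 3 and comes back at 4. It abandons the arenium-ion pathway for a metal-mediated one: Ag2CO3 (10 mol %) with AcOH in DMSO at 120 °C.
- The silver carboxylate extrudes CO2 to give an arylsilver species that is then protonated.
- This process depends on the ortho substituent beside the carboxylate and not on ring nucleophilicity. It runs in a nearly neutral medium, and monovalent silver does not insert into C–Br bonds.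
- The fallback makes no new compound (F0).

**Step 3 is third.**
- Condensation of the weakly basic, ortho-hindered aniline may lag behind direct reduction of the aldehyde, leaving 4 unchanged.
- The fallback sets out from 4 and comes back at 8. It reverses the order of the two N-functionalisations, so that an anion rather than a neutral amine is the nucleophile.
- (CF3CO)2O and pyridine in CH2Cl2 give N-(2,4-dibromo-3-methoxyphenyl)-2,2,2-trifluoroacetamide F4.
- The caesium salt of F4 is then N-alkylated with bromoacetaldehyde diethyl acetal (Cs2CO3, NaI, DMF, 90 °C) in an SN2 reaction, which leads directly to 8.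

Further compounds
F1 | step 5 | 2,4-dibromo-6-iodo-3-methoxyaniline | COc1c(Br)cc(I)c(N)c1Br
F2 | step 5 | 2,4-dibromo-3-methoxy-6-[(trimethylsilyl)ethynyl]aniline | COc1c(Br)cc(C#C[Si](C)(C)C)c(N)c1Br
F3 | step 5 | 2,4-dibromo-6-ethynyl-3-methoxyaniline | COc1c(Br)cc(C#C)c(N)c1Br
F0 | step 2 | none | none
F4 | step 3 | N-(2,4-dibromo-3-methoxyphenyl)-2,2,2-trifluoroacetamide | COc1c(Br)ccc(NC(=O)C(F)(F)F)c1Br
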